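**Retrosynthetic overview**

1. Both non-aromatic rings are cut at their ring olefins. The furanone C3=C4 bond and the chromene C3=C4 bond are made last, in one flask, by a double ring-closing olefin metathesis of the acyclic phenol ester 21 (pyran ring first, then butenolide ring).
2. 21 comes from terminal allene 14 and acrylic acid 19 by an enantioselective rhodium-catalysed carboxylic acid–allene addition, which forms the ester C–O bond and the furanone C5 stereocentre together.
3. 14 comes from the E-allylic alcohol 8 (bromide, propargyl alcohol coupling, reductive alkyne-to-allene transposition). 8 comes from a palladium-catalysed asymmetric O-allylation of vinylphenol 7 (from methylhydroquinone) with carbonate 3 (from geraniol); this sets the quaternary C–O centre, and the terpene supplies the E-trisubstituted olefin.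
4. Enabling feature: furanone C4 is an unsubstituted sp2 CH between C3 (bearing the acyl group and the side chain) and the oxygenated stereocentre C5, so C3=C4 is the metathesis product of a C5 vinyl group and a 2-alkylacrylate held together by the ester. The chromene C3=C4 bond lies likewise between quaternary C2 and arene carbon C4a, and every other olefin of the target is trisubstituted and inert to metathesis.

Key step: step 15

Assumption (remark on the chemistry): the (R,R) antipode of the DACH-phenyl ligand (step 6) and the (S,S) antipode of DIOP (step 13) are taken to deliver the R centres; should either catalyst show the opposite sense, its other antipode is used with nothing else changed.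

**Route**

Step 1
Reactants: 1 geraniol
Product: 2 geranyl methyl carbonate
Conditions: ClCO2Me, pyridine, CH2Cl2, 0 °C
Reagents that add atoms: methyl chloroformate, COC(=O)Cl
Why: Acylation of the primary allylic alcohol by the chloroformate (carbonate formation) installs the leaving group for step 6; no stereocentre is formed and the 2E olefin is untouched.

Step 2
Reactants: 2 geranyl methyl carbonate
Product: 3 (2E,6E)-8-hydroxy-3,7-dimethylocta-2,6-dien-1-yl methyl carbonate
Conditions: SeO2 (0.1 equiv), t-BuOOH (70% aq.), salicylic acid (cat.), CH2Cl2, 0 °C to rt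
Reagents that add atoms: tert-butyl hydroperoxide, CC(C)(C)OO (terminal oxygen source; the oxygen is passed on by catalytic selenium dioxide, O=[Se]=O)
Why: Catalytic SeO2 allylic oxidation (ene reaction then [2,3]-sigmatropic shift) should hydroxylate the E-methyl group of the electron-richer terminal olefin, the 2,3-olefin being deactivated by the allylic carbonate, so the 6E geometry of the new allylic alcohol follows from the mechanism.

Step 3
Reactants: 4 methylhydroquinone
Product: 5 2-methyl-4-(triisopropylsilyloxy)phenol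
Conditions: TIPSCl (1.0 equiv), imidazole, DMF, 0 °C
Reagents that add atoms: triisopropylsilyl chloride, CC(C)[Si](Cl)(C(C)C)C(C)C
Why: Silyl ether formation with a bulky chlorosilane is expected to go mainly to the hydroxyl group that has no ortho substituent, the regioisomer and the bis-ether being removed by chromatography.

Step 4
Reactants: 5 2-methyl-4-(triisopropylsilyloxy)phenol
Product: 6 2-hydroxy-3-methyl-5-(triisopropylsilyloxy)benzaldehyde
Conditions: MgCl2, Et3N, (CH2O)n, MeCN, reflux
Reagents that add atoms: paraformaldehyde (as formaldehyde), C=O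
Why: Magnesium phenoxide-directed ortho-formylation of a phenol (Casnati–Skattebøl reaction) can only reach the single free ortho position, a second formaldehyde serving as hydride acceptor.

Step 5
Reactants: 6 2-hydroxy-3-methyl-5-(triisopropylsilyloxy)benzaldehyde
Product: 7 2-ethenyl-6-methyl-4-(triisopropylsilyloxy)phenol
Conditions: Ph3PCH3Br, KOtBu (2.5 equiv), THF, 0 °C to rt
Reagents that add atoms: methyltriphenylphosphonium bromide, C[P+](c1ccccc1)(c1ccccc1)c1ccccc1.[Br-]
Why: Wittig methylenation of the salicylaldehyde, the first equivalent of base holding the phenol as its phenoxide, which is reprotonated on work-up.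

Step 6
Reactants: 3 (2E,6E)-8-hydroxy-3,7-dimethylocta-2,6-dien-1-yl methyl carbonate; 7 2-ethenyl-6-methyl-4-(triisopropylsilyloxy)phenol
Product: 8 (2E,6R)-6-[2-ethenyl-6-methyl-4-(triisopropylsilyloxy)phenoxy]-2,6-dimethylocta-2,7-dien-1-ol
Conditions: Pd2(dba)3·CHCl3 (2.5 mol %), (R,R)-DACH-phenyl ligand [(1R,2R)-cyclohexane-1,2-diamine bis(2-diphenylphosphinobenzamide)] (7.5 mol %), CH2Cl2, rt
Reagents that add atoms: none
Why: Tsuji–Trost asymmetric allylic O-alkylation: zerovalent palladium ionises the carbonate, and the phenoxide formed by the released methoxide should attack the more substituted terminus of the π-allylpalladium cation inside the chiral pocket of the ligand, which sets the R quaternary C–O centre, while the far less acidic primary alcohol does not compete.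

Step 7
Reactants: 8 (2E,6R)-6-[2-ethenyl-6-methyl-4-(triisopropylsilyloxy)phenoxy]-2,6-dimethylocta-2,7-dien-1-ol
Product: 9 2-{[(3R,6E)-8-bromo-3,7-dimethylocta-1,6-dien-3-yl]oxy}-1-ethenyl-3-methyl-5-(triisopropylsilyloxy)benzene
Conditions: CBr4, PPh3, 2,6-lutidine, CH2Cl2, −20 °C to 0 °C
Reagents that add atoms: carbon tetrabromide, BrC(Br)(Br)Br
Why: Appel bromination of the primary allylic alcohol under buffered, essentially neutral conditions should spare the tertiary allyl aryl ether and the silyl ether and keep the E-olefin.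

Step 8
Reactants: 9 2-{[(3R,6E)-8-bromo-3,7-dimethylocta-1,6-dien-3-yl]oxy}-1-ethenyl-3-methyl-5-(triisopropylsilyloxy)benzene; 10 propargyl alcohol
Product: 11 (5E,9R)-9-[2-ethenyl-6-methyl-4-(triisopropylsilyloxy)phenoxy]-5,9-dimethylundeca-5,10-dien-2-yn-1-ol
Conditions: CuI (20 mol %), K2CO3 (2 equiv), DMF, rt
Reagents that add atoms: none
Why: Copper-catalysed coupling of a terminal alkyne with an allylic bromide (substitution by the copper acetylide at the primary carbon, the SN2′ path being disfavoured because it would create a quaternary carbon) should give the skipped enyne without touching the stereocentre.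

Step 9
Reactants: 11 (5E,9R)-9-[2-ethenyl-6-methyl-4-(triisopropylsilyloxy)phenoxy]-5,9-dimethylundeca-5,10-dien-2-yn-1-ol
Product: 14 2-{[(3R,6E)-3,7-dimethylundeca-1,6,9,10-tetraen-3-yl]oxy}-1-ethenyl-3-methyl-5-(triisopropylsilyloxy)benzene, via propargylic sulfonylhydrazine 12 (not isolated), via propargylic diazene 13 (not isolated)
Conditions: 2-nitrobenzenesulfonylhydrazide, PPh3, DEAD, THF, −15 °C, then rt
Reagents that add atoms: none
Why: Myers allene synthesis: Mitsunobu displacement of the primary propargylic alcohol by the sulfonylhydrazide, loss of the sulfinic acid and retro-ene extrusion of N2 from the diazene should transpose the alkyne into the terminal allene under neutral conditions at or below room temperature.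

Step 10
Reactants: 15 triethyl phosphonoacetate; 16 5-bromo-2-methylpent-2-ene
Product: 17 ethyl 2-(diethoxyphosphoryl)-6-methylhept-5-enoate
Conditions: NaH, DMF, 0 °C to 60 °C
Reagents that add atoms: none
Why: C-Alkylation of the sodium salt of the stabilised phosphonate with a primary alkyl bromide.

Step 11
Reactants: 17 ethyl 2-(diethoxyphosphoryl)-6-methylhept-5-enoate
Product: 18 ethyl 6-methyl-2-methylidenehept-5-enoate
Conditions: 37% aq. HCHO, K2CO3, THF, 70 °C
Reagents that add atoms: formaldehyde, C=O
Why: Horner–Wadsworth–Emmons olefination with formaldehyde gives the 2-alkylacrylate.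

Step 12
Reactants: 18 ethyl 6-methyl-2-methylidenehept-5-enoate
Product: 19 6-methyl-2-methylidenehept-5-enoic acid
Conditions: LiOH, THF/H2O, 0 °C to rt; then 1 M HCl
Reagents that add atoms: lithium hydroxide, [Li+].[OH-] (its oxygen becomes the acid OH)
Why: Saponification of the ethyl ester, hydroxide adding to the ester carbonyl faster than to the 2-alkylated acrylate at low temperature.

Step 13
Reactants: 14 2-{[(3R,6E)-3,7-dimethylundeca-1,6,9,10-tetraen-3-yl]oxy}-1-ethenyl-3-methyl-5-(triisopropylsilyloxy)benzene; 19 6-methyl-2-methylidenehept-5-enoic acid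
Product: 20 (3R,5E,9R)-9-[2-ethenyl-6-methyl-4-(triisopropylsilyloxy)phenoxy]-5,9-dimethylundeca-1,5,10-trien-3-yl 6-methyl-2-methylidenehept-5-enoate
Conditions: [Rh(cod)Cl]2 (2.5 mol %), (S,S)-DIOP (5 mol %), Cs2CO3 (10 mol %), ClCH2CH2Cl, rt
Reagents that add atoms: none
Why: Rhodium-catalysed enantioselective addition of a carboxylic acid to a terminal allene (allene hydro-acyloxylation): the rhodium hydride formed from the acid and monovalent rhodium adds to the terminal C=C, and the carboxylate is delivered to the substituted terminus of the allylrhodium species within the chiral diphosphine environment, which should give the branched allylic ester and set the R carbinol centre, with the silyl ether, the aryl allyl ether and all other olefins as spectators.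

Step 14
Reactants: 20 (3R,5E,9R)-9-[2-ethenyl-6-methyl-4-(triisopropylsilyloxy)phenoxy]-5,9-dimethylundeca-1,5,10-trien-3-yl 6-methyl-2-methylidenehept-5-enoate
Product: 21 (3R,5E,9R)-9-(2-ethenyl-4-hydroxy-6-methylphenoxy)-5,9-dimethylundeca-1,5,10-trien-3-yl 6-methyl-2-methylidenehept-5-enoate
Conditions: TBAF, AcOH (1:1), THF, 0 °C
Reagents that add atoms: none
Why: Fluoride-induced cleavage of the aryl silyl ether, buffered with acetic acid so that the phenoxide is protonated at once and neither the acrylate nor the allylic ester is attacked; no stereocentre is affected.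

Step 15
Reactants: 21 (3R,5E,9R)-9-(2-ethenyl-4-hydroxy-6-methylphenoxy)-5,9-dimethylundeca-1,5,10-trien-3-yl 6-methyl-2-methylidenehept-5-enoate
Product: 23 2'-epi-tuberatolide B, via monocyclised chromene ester 22 (not isolated)
Conditions: second-generation Hoveyda–Grubbs catalyst RuCl2(H2IMes)(=CH-C6H4-2-OiPr) (2 × 5 mol %), degassed toluene (2 mM), argon sparge, 40 °C then 80 °C
Reagents that add atoms: none
Why: Two ring-closing olefin metatheses run through ruthenium alkylidene and metallacyclobutane intermediates (Chauvin mechanism), each releasing ethylene. The closest known reaction types are the closure of allyl 2-alkylacrylates to 3-alkylbutenolides and of 2-vinylaryl tertiary-allyl ethers to 2,2-disubstituted 2H-chromenes with second-generation ruthenium catalysts. The pyran ring of the chromene should close first (six-membered ring, styrenyl alkylidene onto the vinyl group at the quaternary carbon, giving 22), and the butenolide ring then closes at the higher temperature (five-membered ring, alkylidene at the C5 vinyl group onto the 1,1-disubstituted acrylate, forming the furanone C3=C4 bond). No new stereocentre is formed, both ring olefins are necessarily cis, and the two R centres of 21 are carried over unchanged under these neutral conditions. The step needs the two closing pairs to win over the three other olefins and over oligomers; this is secured because the four partners are the only terminal olefins and all others are trisubstituted, because the one competing small-ring closure (a cyclopentene from the quaternary-carbon vinyl group and the neighbouring trisubstituted olefin) is pre-empted when ruthenium loads on the styrene and closes the pyran ring at 40 °C before heating, and because 2 mM dilution suppresses dimerisation.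

**Compound list**

1 | geraniol, (2E)-3,7-dimethylocta-2,6-dien-1-ol | CC(C)=CCC/C(C)=C/CO | starting material
2 | geranyl methyl carbonate, (2E)-3,7-dimethylocta-2,6-dien-1-yl methyl carbonate | CC(C)=CCC/C(C)=C/COC(=O)OC | intermediate
3 | (2E,6E)-8-hydroxy-3,7-dimethylocta-2,6-dien-1-yl methyl carbonate | OC/C(C)=C/CC/C(C)=C/COC(=O)OC | intermediate
4 | methylhydroquinone, 2-methylbenzene-1,4-diol | Cc1cc(O)ccc1O | starting material
5 | 2-methyl-4-(triisopropylsilyloxy)phenol | Cc1cc(O[Si](C(C)C)(C(C)C)C(C)C)ccc1O | intermediate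
6 | 2-hydroxy-3-methyl-5-(triisopropylsilyloxy)benzaldehyde | Cc1cc(O[Si](C(C)C)(C(C)C)C(C)C)cc(C=O)c1O | intermediate
7 | 2-ethenyl-6-methyl-4-(triisopropylsilyloxy)phenol | Cc1cc(O[Si](C(C)C)(C(C)C)C(C)C)cc(C=C)c1O | intermediate
8 | (2E,6R)-6-[2-ethenyl-6-methyl-4-(triisopropylsilyloxy)phenoxy]-2,6-dimethylocta-2,7-dien-1-ol | OC/C(C)=C/CC[C@](C)(C=C)Oc1c(C)cc(O[Si](C(C)C)(C(C)C)C(C)C)cc1C=C | intermediate
9 | 2-{[(3R,6E)-8-bromo-3,7-dimethylocta-1,6-dien-3-yl]oxy}-1-ethenyl-3-methyl-5-(triisopropylsilyloxy)benzene | BrC/C(C)=C/CC[C@](C)(C=C)Oc1c(C)cc(O[Si](C(C)C)(C(C)C)C(C)C)cc1C=C | intermediate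
10 | propargyl alcohol, prop-2-yn-1-ol | C#CCO | starting material
11 | (5E,9R)-9-[2-ethenyl-6-methyl-4-(triisopropylsilyloxy)phenoxy]-5,9-dimethylundeca-5,10-dien-2-yn-1-ol | OCC#CC/C(C)=C/CC[C@](C)(C=C)Oc1c(C)cc(O[Si](C(C)C)(C(C)C)C(C)C)cc1C=C | intermediate
12 | N-[(5E,9R)-9-(aryloxy)-5,9-dimethylundeca-5,10-dien-2-yn-1-yl]-2-nitrobenzenesulfonohydrazide, alkylated at the sulfonyl-bearing nitrogen (aryl = 2-ethenyl-6-methyl-4-(triisopropylsilyloxy)phenyl; formed in the flask in step 9) | NN(CC#CC/C(C)=C/CC[C@](C)(C=C)Oc1c(C)cc(O[Si](C(C)C)(C(C)C)C(C)C)cc1C=C)S(=O)(=O)c1ccccc1[N+](=O)[O-] | intermediate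
13 | [(5E,9R)-9-(aryloxy)-5,9-dimethylundeca-5,10-dien-2-yn-1-yl]diazene (same aryl; formed in the flask in step 9) | N=NCC#CC/C(C)=C/CC[C@](C)(C=C)Oc1c(C)cc(O[Si](C(C)C)(C(C)C)C(C)C)cc1C=C | intermediate
14 | 2-{[(3R,6E)-3,7-dimethylundeca-1,6,9,10-tetraen-3-yl]oxy}-1-ethenyl-3-methyl-5-(triisopropylsilyloxy)benzene | C=C=CC/C(C)=C/CC[C@](C)(C=C)Oc1c(C)cc(O[Si](C(C)C)(C(C)C)C(C)C)cc1C=C | intermediate
15 | triethyl phosphonoacetate | CCOC(=O)CP(=O)(OCC)OCC | starting material
16 | 5-bromo-2-methylpent-2-ene | CC(C)=CCCBr | starting material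
17 | ethyl 2-(diethoxyphosphoryl)-6-methylhept-5-enoate (racemic) | CCOC(=O)C(CCC=C(C)C)P(=O)(OCC)OCC | intermediate
18 | ethyl 6-methyl-2-methylidenehept-5-enoate | CCOC(=O)C(=C)CCC=C(C)C | intermediate
19 | 6-methyl-2-methylidenehept-5-enoic acid | OC(=O)C(=C)CCC=C(C)C | intermediate
20 | (3R,5E,9R)-9-[2-ethenyl-6-methyl-4-(triisopropylsilyloxy)phenoxy]-5,9-dimethylundeca-1,5,10-trien-3-yl 6-methyl-2-methylidenehept-5-enoate | CC(C)=CCCC(=C)C(=O)O[C@@H](C=C)C/C(C)=C/CC[C@](C)(C=C)Oc1c(C)cc(O[Si](C(C)C)(C(C)C)C(C)C)cc1C=C | intermediate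
21 | (3R,5E,9R)-9-(2-ethenyl-4-hydroxy-6-methylphenoxy)-5,9-dimethylundeca-1,5,10-trien-3-yl 6-methyl-2-methylidenehept-5-enoate | CC(C)=CCCC(=C)C(=O)O[C@@H](C=C)C/C(C)=C/CC[C@](C)(C=C)Oc1c(C)cc(O)cc1C=C | intermediate
22 | (3R,5E)-8-[(2R)-6-hydroxy-2,8-dimethyl-2H-chromen-2-yl]-5-methylocta-1,5-dien-3-yl 6-methyl-2-methylidenehept-5-enoate (formed in the flask in step 15) | CC(C)=CCCC(=C)C(=O)O[C@@H](C=C)C/C(C)=C/CC[C@]1(C)C=Cc2cc(O)cc(C)c2O1 | intermediate
23 | 2'-epi-tuberatolide B, (5R)-5-{(2E)-5-[(2R)-6-hydroxy-2,8-dimethyl-2H-chromen-2-yl]-2-methylpent-2-en-1-yl}-3-(4-methylpent-3-en-1-yl)furan-2(5H)-one | CC(C)=CCCC1=C[C@@H](C/C(C)=C/CC[C@]2(C)C=Cc3cc(O)cc(C)c3O2)OC1=O | target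

**Step count and risks**

Total step count: 15. Longest linear sequence: 10 steps (4 → 5 → 6 → 7 → 8 → 9 → 11 → 14 → 20 → 21 → 23; steps 3, 4, 5, 6, 7, 8, 9, 13, 14, 15).

Three steps most likely to fail:

1. Step 13. The allylrhodium intermediate may lose a β-hydride instead of being captured by the carboxylate, because the hydrogens on the carbon between the allene and the trisubstituted olefin are doubly allylic, which would drain the allene into a conjugated triene. The facial selectivity of C–O bond formation on this remote-functionalised substrate may also be low or of the wrong sense. The fallback sets out from enynol 11 and comes back at ester 20; it sets the carbinol centre by reagent control with a predictable sense. Reduction of the propargylic alcohol with NaAlH2(OCH2CH2OMe)2 (THF, 0 °C) should give the E-allylic alcohol (2E,5E,9R)-9-[2-ethenyl-6-methyl-4-(triisopropylsilyloxy)phenoxy]-5,9-dimethylundeca-2,5,10-trien-1-ol F1. Sharpless asymmetric epoxidation (Ti(OiPr)4, D-(−)-diethyl tartrate, t-BuOOH, 4 Å sieves, CH2Cl2, −20 °C) touches only the allylic alcohol olefin and follows the tartrate mnemonic, so it should give the (2R,3R)-epoxy alcohol F2. Iodination (I2, PPh3, imidazole) should give the epoxy iodide F3. Zinc dust in ethanol should open it reductively to the (3R)-allylic alcohol (3R,5E,9R)-9-[2-ethenyl-6-methyl-4-(triisopropylsilyloxy)phenoxy]-5,9-dimethylundeca-1,5,10-trien-3-ol F4, with the carbinol C–O bond untouched. Steglich esterification of F4 with acid 19 (DCC, DMAP, CH2Cl2) then gives 20.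

2. Step 6. The doubly ortho-substituted phenoxide may attack the unsubstituted allyl terminus (linear ether), or may capture the π-allyl complex so slowly that enantioselectivity erodes; the vinylphenol may also oligomerise before it reacts. The fallback sets out from carbonate 3 and salicylaldehyde 6 and comes back at 8; it moves the olefination behind the etherification. Aldehyde 6 is more acidic and is fully ionised by the released methoxide, so it is used as the nucleophile under the same palladium catalysis and should give the aryl ether aldehyde 2-{[(3R,6E)-8-hydroxy-3,7-dimethylocta-1,6-dien-3-yl]oxy}-3-methyl-5-(triisopropylsilyloxy)benzaldehyde F5. Wittig methylenation of F5 (Ph3PCH3Br, KOtBu, THF, 0 °C) then gives 8.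

3. Step 15. During the long, hot period that the slower lactone closure needs, the catalyst may decay, oligomers may form, or the vinyl group at the quaternary carbon may be excised as a cyclopentene with the neighbouring trisubstituted olefin before the pyran ring has closed. The fallback sets out from alcohol 8 and comes back at 22; it takes the chromene closure out of the final step. Ring-closing metathesis of 8 alone (second-generation Grubbs catalyst RuCl2(H2IMes)(PCy3)(=CHPh), CH2Cl2, rt) should give the chromene alcohol (2E)-5-[(2R)-2,8-dimethyl-6-(triisopropylsilyloxy)-2H-chromen-2-yl]-2-methylpent-2-en-1-ol F6. The chemistry of steps 7 to 9 then follows: Appel bromination to the chromene bromide F7, copper-catalysed coupling with propargyl alcohol 10 to the chromene enynol F8, and Myers transposition through the sulfonylhydrazine F9 and the diazene F10 to the chromene allene F11. The chemistry of steps 13 and 14 follows: rhodium-catalysed addition of acid 19 to give the chromene silyl ester F12, and buffered desilylation to 22. 22 is then closed to 23 by the lactone-forming metathesis alone (same ruthenium catalyst as step 15, toluene, 80 °C).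

**Further compounds**

F1 | step 13 | (2E,5E,9R)-9-[2-ethenyl-6-methyl-4-(triisopropylsilyloxy)phenoxy]-5,9-dimethylundeca-2,5,10-trien-1-ol | OC/C=C/C/C(C)=C/CC[C@](C)(C=C)Oc1c(C)cc(O[Si](C(C)C)(C(C)C)C(C)C)cc1C=C
F2 | step 13 | [(2R,3R)-3-{(2E,6R)-6-[2-ethenyl-6-methyl-4-(triisopropylsilyloxy)phenoxy]-2,6-dimethylocta-2,7-dien-1-yl}oxiran-2-yl]methanol | OC[C@H]1O[C@@H]1C/C(C)=C/CC[C@](C)(C=C)Oc1c(C)cc(O[Si](C(C)C)(C(C)C)C(C)C)cc1C=C
F3 | step 13 | (2S,3R)-2-(iodomethyl)-3-{(2E,6R)-6-[2-ethenyl-6-methyl-4-(triisopropylsilyloxy)phenoxy]-2,6-dimethylocta-2,7-dien-1-yl}oxirane | IC[C@H]1O[C@@H]1C/C(C)=C/CC[C@](C)(C=C)Oc1c(C)cc(O[Si](C(C)C)(C(C)C)C(C)C)cc1C=C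
F4 | step 13 | (3R,5E,9R)-9-[2-ethenyl-6-methyl-4-(triisopropylsilyloxy)phenoxy]-5,9-dimethylundeca-1,5,10-trien-3-ol | O[C@@H](C=C)C/C(C)=C/CC[C@](C)(C=C)Oc1c(C)cc(O[Si](C(C)C)(C(C)C)C(C)C)cc1C=C
F5 | step 6 | 2-{[(3R,6E)-8-hydroxy-3,7-dimethylocta-1,6-dien-3-yl]oxy}-3-methyl-5-(triisopropylsilyloxy)benzaldehyde | OC/C(C)=C/CC[C@](C)(C=C)Oc1c(C)cc(O[Si](C(C)C)(C(C)C)C(C)C)cc1C=O
F6 | step 15 | (2E)-5-[(2R)-2,8-dimethyl-6-(triisopropylsilyloxy)-2H-chromen-2-yl]-2-methylpent-2-en-1-ol | OC/C(C)=C/CC[C@]1(C)C=Cc2cc(O[Si](C(C)C)(C(C)C)C(C)C)cc(C)c2O1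
F7 | step 15 | (2R)-2-[(3E)-5-bromo-4-methylpent-3-en-1-yl]-2,8-dimethyl-6-(triisopropylsilyloxy)-2H-chromene | BrC/C(C)=C/CC[C@]1(C)C=Cc2cc(O[Si](C(C)C)(C(C)C)C(C)C)cc(C)c2O1
F8 | step 15 | (5E)-8-[(2R)-2,8-dimethyl-6-(triisopropylsilyloxy)-2H-chromen-2-yl]-5-methyloct-5-en-2-yn-1-ol | OCC#CC/C(C)=C/CC[C@]1(C)C=Cc2cc(O[Si](C(C)C)(C(C)C)C(C)C)cc(C)c2O1
F9 | step 15 | N-{(5E)-8-[(2R)-2,8-dimethyl-6-(triisopropylsilyloxy)-2H-chromen-2-yl]-5-methyloct-5-en-2-yn-1-yl}-2-nitrobenzenesulfonohydrazide, alkylated at the sulfonyl-bearing nitrogen | NN(CC#CC/C(C)=C/CC[C@]1(C)C=Cc2cc(O[Si](C(C)C)(C(C)C)C(C)C)cc(C)c2O1)S(=O)(=O)c1ccccc1[N+](=O)[O-]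
F10 | step 15 | {(5E)-8-[(2R)-2,8-dimethyl-6-(triisopropylsilyloxy)-2H-chromen-2-yl]-5-methyloct-5-en-2-yn-1-yl}diazene | N=NCC#CC/C(C)=C/CC[C@]1(C)C=Cc2cc(O[Si](C(C)C)(C(C)C)C(C)C)cc(C)c2O1
F11 | step 15 | (2R)-2,8-dimethyl-2-[(3E)-4-methylocta-3,6,7-trien-1-yl]-6-(triisopropylsilyloxy)-2H-chromene | C=C=CC/C(C)=C/CC[C@]1(C)C=Cc2cc(O[Si](C(C)C)(C(C)C)C(C)C)cc(C)c2O1
F12 | step 15 | (3R,5E)-8-[(2R)-2,8-dimethyl-6-(triisopropylsilyloxy)-2H-chromen-2-yl]-5-methylocta-1,5-dien-3-yl 6-methyl-2-methylidenehept-5-enoate | CC(C)=CCCC(=C)C(=O)O[C@@H](C=C)C/C(C)=C/CC[C@]1(C)C=Cc2cc(O[Si](C(C)C)(C(C)C)C(C)C)cc(C)c2O1
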